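**Remark (assumption):** scutellarein (8) is taken as a purchasable natural product. Compounds 8 to 14 are named with the plain locants of a single flavone (O5, O6, O7, O4'); these become O5'', O6'', O7'' and O4''' in 16 and 17.

## Analysis of the target

Neocryptomerin is a biflavone of the hinokiflavone type. A 5-hydroxy-7-methoxyflavone (rings A, C and B, unprimed and primed locants) is joined through its C4' oxygen to C6'' of a scutellarein unit (chromone rings A'' and C'', aryl ring B''). There is no stereocentre, and the diaryl ether rotates freely, so the problem is one of regiochemistry and of telling six peripheral oxygens apart. O7 must stay methylated, O5, O5'', O7'' and O4''' must end free, and one oxygen is the bridge. Both γ-pyranone rings are opened by hydroxide, alkoxide and organolithium reagents. Ring A'' with its 5,7-dihydroxy-6-aryloxy pattern can isomerise to the 8-aryloxy isomer by Wessely–Moser ring opening in hot strong acid, and the free polyphenol is poorly soluble. The hardest structural point is the bridge oxygen at C6'', which is flanked by oxygenated C5'' and C7'' and must be singled out among four hydroxyls. The strategy rests on ring A of the methoxyflavone half: C8a (bearing O1) and C4a (bearing the C4 carbonyl) are neighbours, and the C5 oxygen sits next to C4a. This is the pattern a 3,5-dialkoxybenzyne produces when it takes an oxygen nucleophile at the carbon remote from its flanking alkoxy group and an acyl group at the other. All three bonds of ring C (C8a–O1, C4a–C4, O1–C2) can therefore be made in one operation from an aryne and an arylpropiolic acid that already carries the whole scutellarein half.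

## Retrosynthetic reasoning

**17 to 16.** The last cut removes four O-alkyl groups: the benzyl ethers on O5'', O7'' and O4''' and the methyl ether on O5. Free phenols would capture the aryne of the key step and make every intermediate insoluble, so they appear only at the end. The O5 methyl is the only methyl ether peri to a carbonyl, so a chelating Lewis acid can remove it and leave the O7 methyl. The forward reaction must distinguish two methyl ethers by position alone and must not use hot protic acid, which would move the bridge from C6'' to C8''.

**16 to 7 and 14.** Three bonds of ring C are cut: C8a–O1, C4a–C4 and O1–C2. Cutting here removes the pyranone and leaves ring A as an intact benzene with the right oxygen pattern. It also splits the molecule into a small symmetric-derived aryne precursor (7) and one acid (14) that holds everything else. No ortho-hydroxyacetophenone is needed, and the two methoxy groups need no differentiation before the coupling. In the forward direction the aryne released from 7 must accept the carboxylate oxygen at the carbon remote from its flanking methoxy group, pass the acyl group to the neighbouring carbon, and let the new phenoxide close 6-endo onto the ynone.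

**14 to 13 to 12.** The carboxyl carbon and then the terminal acetylenic carbon are removed. The propiolic acid is the least stable compound of the route, so it is made immediately before use. Both carbons are added by methods that need no organolithium reagent: catalytic C–H carboxylation of 13 and a diazophosphonate homologation of aldehyde 12. The C4 carbonyl of the flavone in 12 and 13 would not survive a lithium acetylide route.

**12 to 9 and 10 (through 11).** The diaryl ether is cut on the ring B side. The formyl group of 10 activates the fluoride for addition–elimination and is also the handle for the alkyne. Cutting on the other side would need a 6-haloflavone flanked by two alkoxy groups, a poor electrophile. The ether is formed while O5 is still a chelated, unreactive hydroxyl (11), and O5 is benzylated afterwards. The forward reaction must arylate O6 and not O5.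

**9 to 8.** Two benzyl ethers are removed. Exhaustive benzylation of 8 would cap O6 before O5, so a 6-phenol with O5 protected cannot be made directly. The benzylation is therefore stopped at the 7,4'-diether. This uses the acidity order of 8: O7–H and O4'–H are vinylogous acids, O6–H is an ordinary phenol, and O5–H is hydrogen-bonded.

**7 to 5 to 2 to 1.** The O–S bond and the C2–Si bond are cut. The carbamate of 2 serves twice: it directs lithiation to the one ring position flanked by both an oxygen director and a methoxy group, and in 5 it is the masked phenol that becomes the triflate. The symmetry of 1 makes the two such positions identical.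

## Alternatives that were turned down

**Alternative 1:** Ring B is disconnected at C2'–C3' and C4'–C5'. In the forward direction the ynol ether A1 (5,7,4'-tri-O-benzyl-6-O-ethynylscutellarein) would add across C3 and C6 of methyl coumalate A2 in an inverse-demand Diels–Alder reaction. Loss of CO2 would then aromatise the adduct to the 4-aryloxybenzoate A3.
- For: the para regiochemistry is inherent to coumalate with electron-rich alkynes, no charged intermediate is involved, and A3 is a robust ester. On mildness of the key step this alternative is stronger than the chosen route.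
- Against: ring B is an unsubstituted para-phenylene, available ready-made in 10, and A3 could be reached in one SNAr step from a para-fluorobenzoate. Aryl ynol ethers are made with strong base, which the pyranone would not tolerate, and they hydrolyse easily. A3 still lacks rings A and C of the methoxyflavone half, so at least three further steps and the O5/O7 differentiation remain.
- Comparison: the chosen strategy spends its key step on a ring the target actually needs built.

**Alternative 2:** Ring A of the methoxyflavone half is unravelled at C4a–C5, and ring C at O1–C2, to the open-chain methyl (E)-3-methoxy-5,7,9-trioxo-9-arylnon-2-enoate A4. In the forward direction Mg(OMe)2 would promote Claisen-type attack of the C4a methylene on the ester carbon, and acid would then close the pyranone to give A5 (5'',7'',4'''-tri-O-benzylneocryptomerin).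
- For: it is biomimetic, and it delivers O5–H free and O7 methylated directly from the cyclisation. On that point it is stronger than the chosen route, which needs a late chelation-controlled demethylation.
- Against: A4 has three enolisable methylenes and several closure modes (aldol to a resorcylate, O-attack to a pyrone, the wanted Claisen). Its assembly needs polyanion acylations in the presence of the base-sensitive ring C''.
- Comparison: the chosen route buys ring A as an aromatic with its oxygens in place, handles no polycarbonyl chain, and merges the demethylation with the debenzylation, so it costs no extra step.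

**Alternative 3:** Ring A'' is disconnected at C4a''–C5''. The precursor A6 is a 6-aryl-4-pyranone bearing a 2-aryloxy-3-oxobutanoate side chain (racemic at the aryloxy carbon, which is lost on aromatisation). Base would form an extended enolate whose pyranone C3 attacks the ester carbonyl, giving A7 (5,4'''-di-O-benzylneocryptomerin).
- For: the hindered C6''–O bond is made by substitution at an sp3 carbon before ring A'' exists. This avoids both the selective protection of 8 and arylation of a doubly flanked phenoxide, and on that point it is stronger than the chosen route.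
- Against: the α-aryloxy β-keto ester is deprotonated first at its most acidic carbon, so the key step needs a dianion. Pyranone C3 is a weak nucleophile, and competing self-condensation and loss of aryloxide are likely. The complete methoxyflavone half and a functionalised pyranone must both be made first, which makes the route longer.
- Comparison: the chosen route takes ring A'' finished from 8 and forms its key bonds through an aryne, whose reactivity does not depend on a marginal enolate.

Key step: step 8

## Route

**Step 1**
Reactants: 1 3,5-dimethoxyphenol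
Product: 2 3,5-dimethoxyphenyl N-isopropylcarbamate
Conditions: i-PrNCO, Et3N (cat.), CH2Cl2, rt
Reagents that add atoms: isopropyl isocyanate, CC(C)N=C=O
Why: Base-catalysed addition of a phenol to an isocyanate (carbamoylation); the N–H carbamate is chosen because it becomes a strong ortho-director once N-silylated and can later be removed under mild amine conditions.

**Step 2**
Reactants: 2 3,5-dimethoxyphenyl N-isopropylcarbamate
Product: 5 3,5-dimethoxy-2-(trimethylsilyl)phenyl N-isopropylcarbamate, via N-silyl carbamate 3 (not isolated), via N-silyl 2-trimethylsilyl carbamate 4 (not isolated)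
Conditions: TBSOTf, TMEDA, Et2O, 0 °C to rt; n-BuLi, TMEDA, -78 °C; TMSCl, -78 °C to rt; aq NaHSO4
Reagents that add atoms: chlorotrimethylsilane, C[Si](C)(C)Cl
Why: Directed ortho-metalation: in situ N-silylation masks the N–H, and n-BuLi/TMEDA should then lithiate C2, the only kind of site flanked by both the carbamate and a methoxy group (C6 is its mirror image), in preference to C4 between two weaker methoxy directors. TMSCl traps the aryllithium and the acidic work-up hydrolyses the N–Si bond.

**Step 3**
Reactants: 5 3,5-dimethoxy-2-(trimethylsilyl)phenyl N-isopropylcarbamate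
Product: 7 3,5-dimethoxy-2-(trimethylsilyl)phenyl trifluoromethanesulfonate, via 3,5-dimethoxy-2-(trimethylsilyl)phenol 6 (not isolated)
Conditions: DBU, Et2NH, MeCN, 40 °C; then PhNTf2, rt
Reagents that add atoms: N-phenylbis(trifluoromethanesulfonimide), O=S(=O)(N(c1ccccc1)S(=O)(=O)C(F)(F)F)C(F)(F)F
Why: DBU deprotonates the carbamate N–H, E1cB loss of the phenoxide follows and Et2NH traps the isocyanate as a urea; the phenoxide is then O-sulfonylated by PhNTf2 in the same pot, without the fluoride or strong acid that would strip the C-silyl group.

**Step 4**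
Reactants: 8 scutellarein
Product: 9 7,4'-di-O-benzylscutellarein
Conditions: BnBr (2.05 equiv), K2CO3, DMF, 0 °C to rt, Ar
Reagents that add atoms: benzyl bromide, BrCc1ccccc1
Why: Williamson etherification ordered by phenol acidity: O7–H and O4'–H are conjugated to the C4 carbonyl and alkylate first, O6–H is an ordinary hindered phenol and O5–H is hydrogen-bonded to the carbonyl, so two equivalents of BnBr should stop at the 7,4'-diether.

**Step 5**
Reactants: 9 7,4'-di-O-benzylscutellarein; 10 4-fluorobenzaldehyde
Product: 12 4-({5,7-bis(benzyloxy)-2-[4-(benzyloxy)phenyl]-4-oxo-4H-chromen-6-yl}oxy)benzaldehyde, via 5-hydroxy aldehyde 11 (not isolated)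
Conditions: K2CO3, DMF, 90 °C, Ar; then BnBr, KI (cat.), 60 °C
Reagents that add atoms: benzyl bromide, BrCc1ccccc1
Why: Nucleophilic aromatic substitution (addition–elimination) of the para-formyl-activated fluoride by the O6 phenoxide, the more acidic and unchelated hydroxyl of the 5,6-diol. The chelated O5–H is then benzylated in the same pot under forcing Williamson conditions, so that no phenol is left to capture the aryne in step 8.

**Step 6**
Reactants: 12 4-({5,7-bis(benzyloxy)-2-[4-(benzyloxy)phenyl]-4-oxo-4H-chromen-6-yl}oxy)benzaldehyde
Product: 13 5,7-bis(benzyloxy)-2-[4-(benzyloxy)phenyl]-6-(4-ethynylphenoxy)-4H-chromen-4-one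
Conditions: dimethyl (1-diazo-2-oxopropyl)phosphonate, K2CO3, MeOH/THF, 0 °C to rt
Reagents that add atoms: dimethyl (1-diazo-2-oxopropyl)phosphonate, CC(=O)C(=[N+]=[N-])P(=O)(OC)OC
Why: Seyferth–Gilbert homologation (Ohira–Bestmann variant): methanolysis frees the diazomethylphosphonate anion, olefination of the aldehyde gives a diazoalkene, and loss of N2 with 1,2-hydride shift gives the terminal alkyne. The carbonate/methanol medium spares the pyranone, which a dibromoolefin/n-BuLi sequence would not.

**Step 7**
Reactants: 13 5,7-bis(benzyloxy)-2-[4-(benzyloxy)phenyl]-6-(4-ethynylphenoxy)-4H-chromen-4-one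
Product: 14 3-[4-({5,7-bis(benzyloxy)-2-[4-(benzyloxy)phenyl]-4-oxo-4H-chromen-6-yl}oxy)phenyl]prop-2-ynoic acid
Conditions: CO2 (1 atm), AgI (cat.), Cs2CO3, DMF, 50 °C; cold dil. HCl
Reagents that add atoms: carbon dioxide, O=C=O
Why: Silver-catalysed C–H carboxylation of a terminal alkyne: AgI and Cs2CO3 form the silver acetylide, which inserts CO2 to give the caesium propiolate. No organolithium reagent is involved, so the C4 carbonyl is untouched, and cold acidification frees the acid before it can lose CO2.

**Step 8**
Reactants: 7 3,5-dimethoxy-2-(trimethylsilyl)phenyl trifluoromethanesulfonate; 14 3-[4-({5,7-bis(benzyloxy)-2-[4-(benzyloxy)phenyl]-4-oxo-4H-chromen-6-yl}oxy)phenyl]prop-2-ynoic acid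
Product: 16 5-O-methyl-5'',7'',4'''-tri-O-benzylneocryptomerin, via hydroxyaryl ynone 15 (not isolated)
Conditions: Cs2CO3 (1.1 equiv), THF, rt; then 7 (1.5 equiv), CsF (4 equiv), THF, 125 °C, sealed tube
Reagents that add atoms: none
Why: Fluoride attacks the silicon of 7 and triflate leaves, so 3,5-dimethoxybenzyne is released slowly and stays dilute. The caesium carboxylate of 14 adds through oxygen to the aryne carbon remote from the flanking methoxy group (the future C8a), because that leaves the aryl anion on the carbon next to the inductively withdrawing methoxy group (the future C4a). In hot aprotic THF this anion attacks its own ester carbonyl through a four-centre transition state and the old C–O bond breaks, which amounts to insertion of the aryne into the C–O bond of the acid and gives the caesium phenoxide of ynone 15. The closest known reaction type is exactly this aryne insertion into carboxylic acids to give ortho-hydroxyaryl ketones, which with unsaturated acids is followed in the same flask by conjugate closure of the phenoxide to a benzopyranone. Ring C closes by 6-endo-dig oxa-Michael addition of the phenoxide to the β-carbon of the ynone (O1–C2), and the allenolate is protonated at C3 by hydrogencarbonate. Three selectivities are needed: the site of addition on the aryne, secured by the methoxy group beside the triple bond; acyl shift instead of protonation to a plain aryl ester, secured by preforming the carboxylate with Cs2CO3 so that no acidic proton is present; and 6-endo instead of 5-exo closure, secured because only attack at the β-carbon gives a carbonyl-stabilised anion when neither a π-acidic metal nor a protic solvent is present. No stereocentre is formed. The benzyl ethers, the diaryl ether and the pyranone of the scutellarein half offer the aryne no acidic or nucleophilic site, and the two methoxy groups need no differentiation because the one that ends at C5 is removed by chelation in step 9.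

**Step 9**
Reactants: 16 5-O-methyl-5'',7'',4'''-tri-O-benzylneocryptomerin
Product: 17 neocryptomerin
Conditions: BCl3, C6HMe5, CH2Cl2, -78 °C to rt; then H2O
Reagents that add atoms: none
Why: Lewis-acid ether cleavage: BCl3 removes the three benzyl groups as benzyl cations, which pentamethylbenzene traps so that the electron-rich ring A'' is not C-benzylated. The 5-methyl ether is cleaved through the six-membered boron chelate with the C4 carbonyl, while the unchelated 7-methyl ether and the diaryl ether are inert to BCl3 at or below room temperature, and no hot protic acid is present to trigger Wessely–Moser isomerisation.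

## Compound list

1 | 3,5-dimethoxyphenol | COc1cc(O)cc(OC)c1 | starting material
2 | 3,5-dimethoxyphenyl N-isopropylcarbamate | COc1cc(OC)cc(OC(=O)NC(C)C)c1 | intermediate
3 | 3,5-dimethoxyphenyl N-(tert-butyldimethylsilyl)-N-isopropylcarbamate (formed in situ) | COc1cc(OC)cc(OC(=O)N(C(C)C)[Si](C)(C)C(C)(C)C)c1 | intermediate
4 | 3,5-dimethoxy-2-(trimethylsilyl)phenyl N-(tert-butyldimethylsilyl)-N-isopropylcarbamate (formed in situ) | COc1cc(OC)c([Si](C)(C)C)c(OC(=O)N(C(C)C)[Si](C)(C)C(C)(C)C)c1 | intermediate
5 | 3,5-dimethoxy-2-(trimethylsilyl)phenyl N-isopropylcarbamate | COc1cc(OC)c([Si](C)(C)C)c(OC(=O)NC(C)C)c1 | intermediate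
6 | 3,5-dimethoxy-2-(trimethylsilyl)phenol (formed in situ) | COc1cc(OC)c([Si](C)(C)C)c(O)c1 | intermediate
7 | 3,5-dimethoxy-2-(trimethylsilyl)phenyl trifluoromethanesulfonate | COc1cc(OC)c([Si](C)(C)C)c(OS(=O)(=O)C(F)(F)F)c1 | intermediate
8 | scutellarein (5,6,7-trihydroxy-2-(4-hydroxyphenyl)-4H-chromen-4-one) | O=c1cc(-c2ccc(O)cc2)oc2cc(O)c(O)c(O)c12 | starting material
9 | 7,4'-di-O-benzylscutellarein (7-(benzyloxy)-2-[4-(benzyloxy)phenyl]-5,6-dihydroxy-4H-chromen-4-one) | O=c1cc(-c2ccc(OCc3ccccc3)cc2)oc2cc(OCc3ccccc3)c(O)c(O)c12 | intermediate
10 | 4-fluorobenzaldehyde | O=Cc1ccc(F)cc1 | starting material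
11 | 4-({7-(benzyloxy)-2-[4-(benzyloxy)phenyl]-5-hydroxy-4-oxo-4H-chromen-6-yl}oxy)benzaldehyde (formed in situ) | O=Cc1ccc(Oc2c(OCc3ccccc3)cc3oc(-c4ccc(OCc5ccccc5)cc4)cc(=O)c3c2O)cc1 | intermediate
12 | 4-({5,7-bis(benzyloxy)-2-[4-(benzyloxy)phenyl]-4-oxo-4H-chromen-6-yl}oxy)benzaldehyde | O=Cc1ccc(Oc2c(OCc3ccccc3)cc3oc(-c4ccc(OCc5ccccc5)cc4)cc(=O)c3c2OCc2ccccc2)cc1 | intermediate
13 | 5,7-bis(benzyloxy)-2-[4-(benzyloxy)phenyl]-6-(4-ethynylphenoxy)-4H-chromen-4-one | C#Cc1ccc(Oc2c(OCc3ccccc3)cc3oc(-c4ccc(OCc5ccccc5)cc4)cc(=O)c3c2OCc2ccccc2)cc1 | intermediate
14 | 3-[4-({5,7-bis(benzyloxy)-2-[4-(benzyloxy)phenyl]-4-oxo-4H-chromen-6-yl}oxy)phenyl]prop-2-ynoic acid | OC(=O)C#Cc1ccc(Oc2c(OCc3ccccc3)cc3oc(-c4ccc(OCc5ccccc5)cc4)cc(=O)c3c2OCc2ccccc2)cc1 | intermediate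
15 | 5,7-bis(benzyloxy)-2-[4-(benzyloxy)phenyl]-6-{4-[3-(2-hydroxy-4,6-dimethoxyphenyl)-3-oxoprop-1-yn-1-yl]phenoxy}-4H-chromen-4-one (formed in situ) | COc1cc(O)c(C(=O)C#Cc2ccc(Oc3c(OCc4ccccc4)cc4oc(-c5ccc(OCc6ccccc6)cc5)cc(=O)c4c3OCc3ccccc3)cc2)c(OC)c1 | intermediate
16 | 5-O-methyl-5'',7'',4'''-tri-O-benzylneocryptomerin (5,7-bis(benzyloxy)-2-[4-(benzyloxy)phenyl]-6-[4-(5,7-dimethoxy-4-oxo-4H-chromen-2-yl)phenoxy]-4H-chromen-4-one) | COc1cc(OC)c2c(=O)cc(-c3ccc(Oc4c(OCc5ccccc5)cc5oc(-c6ccc(OCc7ccccc7)cc6)cc(=O)c5c4OCc4ccccc4)cc3)oc2c1 | intermediate
17 | neocryptomerin (5,7-dihydroxy-6-[4-(5-hydroxy-7-methoxy-4-oxo-4H-chromen-2-yl)phenoxy]-2-(4-hydroxyphenyl)-4H-chromen-4-one) | COc1cc(O)c2c(=O)cc(-c3ccc(Oc4c(O)cc5oc(-c6ccc(O)cc6)cc(=O)c5c4O)cc3)oc2c1 | target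

## Step count and risk

Total step count: 9. Longest linear sequence: 6 steps (8 to 9 to 12 to 13 to 14 to 16 to 17); the aryne precursor 7 is made in a 3-step side branch from 1.

**Step 8 (key step).**
- Risk: the ortho-aryl anion may be protonated before the acyl shift, leaving only the 3,5-dimethoxyphenyl ester of 14. The caesium propiolate may lose CO2 at the temperature the acyl shift needs. The phenoxide of 15 may be O-arylated by a second aryne before it closes.
- Fallback: set out from aldehyde 12 and build ring C from a chalcone. Claisen–Schmidt condensation of 12 with 2'-hydroxy-4',6'-dimethoxyacetophenone (Ba(OH)2, MeOH/THF, rt) should give the 2'-hydroxychalcone F1. Oxidative cyclisation (I2 cat., DMSO, 120 °C) then returns to the route at 16.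

**Step 4.**
- Risk: loss of site selectivity, with benzylation reaching O6 or stopping at mono-ethers, because the acidity gap between O4'–H and O6–H is smaller than that between O7–H and O6–H.
- Fallback: set out from 8 with a catechol-type acetal. Dichlorodiphenylmethane (Ph2O, 170 °C) ties O6 and O7 together as 6,7-O-diphenylmethylenescutellarein F2. BnBr/K2CO3 then benzylates only O4' to give the acetal F3, aqueous AcOH at reflux frees 4'-O-benzylscutellarein F4, and one equivalent of BnBr with K2CO3 alkylates the most acidic remaining hydroxyl, O7, to return at 9.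

**Step 5.**
- Risk: arylation at O5 or at both oxygens, base-induced O6-to-O5 aryl migration of Smiles type in 11, or oxidative degradation of the 5,6-diol in hot basic DMF.
- Fallback: set out from 9 and make the nucleophile unambiguous before the substitution. Chloromethyl methyl ether with i-Pr2NEt should cap only the unchelated O6 to give the 6-O-methoxymethyl ether F5. BnBr/K2CO3 in DMF at 60 °C benzylates O5 to give F6, and HCl in MeOH removes the acetal to give 5,7,4'-tri-O-benzylscutellarein F7. Its single free hydroxyl then reacts with 10 (K2CO3, DMF, 90 °C) to return at 12.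

**Step 7.**
- Risk: incomplete C–H carboxylation, or loss of CO2 from the propiolate during acidification and isolation.
- Fallback: set out from 13 by acylation and hydrolysis. Deprotonation with LiN(SiMe3)2 (THF, -78 °C) and trapping with methyl chloroformate should give the methyl propiolate F8, which LiOH in THF/H2O at 0 °C saponifies to return at 14.

**Step 9.**
- Risk: incomplete cleavage of the chelated methyl ether at a temperature at which the debenzylated polyphenol stays in solution, or C-benzylation of ring A'' if cation trapping is too slow.
- Fallback: set out from 16 in two stages with different mechanisms. Hydrogenolysis (H2, Pd(OH)2 on carbon, THF/MeOH) removes the benzyl groups to give 5-O-methylneocryptomerin F9. AlCl3 in MeCN at 50 °C then cleaves only the peri methyl ether through its aluminium chelate and arrives at 17.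

## Further compounds

F1 | step 8 | (E)-2'-hydroxy-4',6'-dimethoxychalcone of aldehyde 12 (5,7-bis(benzyloxy)-2-[4-(benzyloxy)phenyl]-6-{4-[(E)-3-(2-hydroxy-4,6-dimethoxyphenyl)-3-oxoprop-1-en-1-yl]phenoxy}-4H-chromen-4-one) | COc1cc(O)c(C(=O)/C=C/c2ccc(Oc3c(OCc4ccccc4)cc4oc(-c5ccc(OCc6ccccc6)cc5)cc(=O)c4c3OCc3ccccc3)cc2)c(OC)c1
F2 | step 4 | 6,7-O-diphenylmethylenescutellarein | O=c1cc(-c2ccc(O)cc2)oc2cc3c(c(O)c12)OC(c1ccccc1)(c1ccccc1)O3
F3 | step 4 | 4'-O-benzyl-6,7-O-diphenylmethylenescutellarein | O=c1cc(-c2ccc(OCc3ccccc3)cc2)oc2cc3c(c(O)c12)OC(c1ccccc1)(c1ccccc1)O3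
F4 | step 4 | 4'-O-benzylscutellarein | O=c1cc(-c2ccc(OCc3ccccc3)cc2)oc2cc(O)c(O)c(O)c12
F5 | step 5 | 7,4'-di-O-benzyl-6-O-(methoxymethyl)scutellarein | O=c1cc(-c2ccc(OCc3ccccc3)cc2)oc2cc(OCc3ccccc3)c(OCOC)c(O)c12
F6 | step 5 | 5,7,4'-tri-O-benzyl-6-O-(methoxymethyl)scutellarein | O=c1cc(-c2ccc(OCc3ccccc3)cc2)oc2cc(OCc3ccccc3)c(OCOC)c(OCc3ccccc3)c12
F7 | step 5 | 5,7,4'-tri-O-benzylscutellarein | O=c1cc(-c2ccc(OCc3ccccc3)cc2)oc2cc(OCc3ccccc3)c(O)c(OCc3ccccc3)c12
F8 | step 7 | methyl 3-[4-({5,7-bis(benzyloxy)-2-[4-(benzyloxy)phenyl]-4-oxo-4H-chromen-6-yl}oxy)phenyl]prop-2-ynoate | COC(=O)C#Cc1ccc(Oc2c(OCc3ccccc3)cc3oc(-c4ccc(OCc5ccccc5)cc4)cc(=O)c3c2OCc2ccccc2)cc1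
F9 | step 9 | 5-O-methylneocryptomerin | COc1cc(OC)c2c(=O)cc(-c3ccc(Oc4c(O)cc5oc(-c6ccc(O)cc6)cc(=O)c5c4O)cc3)oc2c1
A1 | alternative 1 | 5,7-bis(benzyloxy)-2-[4-(benzyloxy)phenyl]-6-(ethynyloxy)-4H-chromen-4-one | C#COc1c(OCc2ccccc2)cc2oc(-c3ccc(OCc4ccccc4)cc3)cc(=O)c2c1OCc1ccccc1
A2 | alternative 1 | methyl coumalate (methyl 2-oxo-2H-pyran-5-carboxylate) | COC(=O)c1ccc(=O)oc1
A3 | alternative 1 | methyl 4-[(5,7,4'-tri-O-benzylscutellarein-6-yl)oxy]benzoate | COC(=O)c1ccc(Oc2c(OCc3ccccc3)cc3oc(-c4ccc(OCc5ccccc5)cc4)cc(=O)c3c2OCc2ccccc2)cc1
A4 | alternative 2 | methyl (E)-3-methoxy-5,7,9-trioxo-9-[4-({5,7-bis(benzyloxy)-2-[4-(benzyloxy)phenyl]-4-oxo-4H-chromen-6-yl}oxy)phenyl]non-2-enoate | CO/C(CC(=O)CC(=O)CC(=O)c1ccc(Oc2c(OCc3ccccc3)cc3oc(-c4ccc(OCc5ccccc5)cc4)cc(=O)c3c2OCc2ccccc2)cc1)=C/C(=O)OC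
A5 | alternative 2 | 5'',7'',4'''-tri-O-benzylneocryptomerin | COc1cc(O)c2c(=O)cc(-c3ccc(Oc4c(OCc5ccccc5)cc5oc(-c6ccc(OCc7ccccc7)cc6)cc(=O)c5c4OCc4ccccc4)cc3)oc2c1
A6 | alternative 3 | methyl 2-{4-[5-(benzyloxy)-7-methoxy-4-oxo-4H-chromen-2-yl]phenoxy}-4-{6-[4-(benzyloxy)phenyl]-4-oxo-4H-pyran-2-yl}-3-oxobutanoate (racemic) | COC(=O)C(Oc1ccc(-c2cc(=O)c3c(OCc4ccccc4)cc(OC)cc3o2)cc1)C(=O)Cc1cc(=O)cc(-c2ccc(OCc3ccccc3)cc2)o1
A7 | alternative 3 | 5,4'''-di-O-benzylneocryptomerin | COc1cc(OCc2ccccc2)c2c(=O)cc(-c3ccc(Oc4c(O)cc5oc(-c6ccc(OCc7ccccc7)cc6)cc(=O)c5c4O)cc3)oc2c1
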